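The tetrasubstituted C8=C9 alkene of ring B (labdane locants) is read as the new π bond of a [4+2] adduct. A type 1 intramolecular Diels–Alder reaction of an acyclic triene joins the C7=C8–C9=C10 diene to the C5=C6 vinyl group through the C1–C4 tether. One operation closes rings A and B and creates the C10 quaternary centre and C5, with the (E)-geometry of C9=C10 and the C3 bromide relaying the stereochemistry. The precursor already carries everything else: the C3–Br centre from CBS reduction and invertive Appel bromination, the side chain from (R)-linalool, and the diene geometry from syn-carbocupration of an ynoate.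

Key step: step 12

Remark: locants are labdane locants (ring A = C1–C5 and C10, ring B = C5–C10, side chain C11–C16, C17 on C8, C18 and C19 on C4, C20 on C10); commercial (R)-(−)-linalool is assumed to be used at, or upgraded to, high enantiomeric purity, because C13 comes from it unchanged.

Step 1
Reactants: 1 (R)-(−)-linalool
Product: 2 triethyl(((3R)-3,7-dimethylocta-1,6-dien-3-yl)oxy)silane
Conditions: TESOTf, 2,6-lutidine, CH2Cl2, −78 to 0 °C
Reagents that add atoms: triethylsilyl trifluoromethanesulfonate, CC[Si](CC)(CC)OS(=O)(=O)C(F)(F)F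
Why: Silyl ether formation with a silyl triflate, reactive enough for the tertiary allylic alcohol; no stereocentre is formed, C13 is untouched, and the ether blocks ionisation of the alcohol in steps 2 to 12.

Step 2
Reactants: 2 triethyl(((3R)-3,7-dimethylocta-1,6-dien-3-yl)oxy)silane
Product: 4 (R)-4-methyl-4-(triethylsilyloxy)hex-5-enal, via secondary ozonide 3 (not isolated)
Conditions: O3 (1.0 equiv, Sudan Red 7B end point), CH2Cl2, −78 °C; then PPh3, −78 °C to rt
Reagents that add atoms: ozone, [O-][O+]=O
Why: Ozonolysis with reductive work-up: the electron-rich isopropylidene alkene should be consumed well before the monosubstituted vinyl group when ozone is metered to an indicator end point, and the aldehyde carbon becomes C9.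

Step 3
Reactants: 4 (R)-4-methyl-4-(triethylsilyloxy)hex-5-enal
Product: 5 (R)-3-methyl-3-(triethylsilyloxy)hept-1-en-6-yne
Conditions: dimethyl (1-diazo-2-oxopropyl)phosphonate, K2CO3, MeOH, 0 °C to rt
Reagents that add atoms: dimethyl (1-diazo-2-oxopropyl)phosphonate, COP(=O)(OC)C(=[N+]=[N-])C(C)=O
Why: Seyferth–Gilbert homologation in its Ohira–Bestmann form converts the unbranched aldehyde into the terminal alkyne under mild carbonate conditions that the silyl ether tolerates; the new terminal carbon is C10.

Step 4
Reactants: 5 (R)-3-methyl-3-(triethylsilyloxy)hept-1-en-6-yne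
Product: 7 methyl (R)-6-methyl-6-(triethylsilyloxy)oct-7-en-2-ynoate, via lithium acetylide 6 (not isolated)
Conditions: n-BuLi, THF, −78 °C; then ClCO2Me, −78 to 0 °C
Reagents that add atoms: methyl chloroformate, COC(=O)Cl
Why: Deprotonation of the terminal alkyne and C-acylation of the acetylide with a chloroformate gives the 2-alkynoate needed as conjugate acceptor; the ester carbon is C1.

Step 5
Reactants: 7 methyl (R)-6-methyl-6-(triethylsilyloxy)oct-7-en-2-ynoate
Product: 9 methyl (2E,6R)-2,6-dimethyl-3-(prop-1-en-2-yl)-6-(triethylsilyloxy)octa-2,7-dienoate, via alkenylcopper adduct 8 (not isolated)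
Conditions: isopropenylmagnesium bromide (2.2 equiv), CuBr·SMe2 (1.1 equiv), THF, −78 °C; then HMPA, MeI, −78 to −20 °C
Reagents that add atoms: isopropenylmagnesium bromide, CC(=C)[Mg]Br; iodomethane, CI
Why: Conjugate carbocupration of the ynoate is a syn addition that places the isopropenyl group (C8) on C9 and copper on C10 on the same side, and C-methylation of this α-cuprio acrylate with HMPA at low temperature should proceed with retention, giving the tetrasubstituted C9=C10 bond as the (E)-isomer with C8 trans to C1.

Step 6
Reactants: 9 methyl (2E,6R)-2,6-dimethyl-3-(prop-1-en-2-yl)-6-(triethylsilyloxy)octa-2,7-dienoate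
Product: 10 (2E,6R)-2,6-dimethyl-3-(prop-1-en-2-yl)-6-(triethylsilyloxy)octa-2,7-dien-1-ol
Conditions: DIBAL-H (2.5 equiv), CH2Cl2, −78 °C; Rochelle salt work-up
Reagents that add atoms: none
Why: 1,2-Reduction of the α,β-unsaturated ester with DIBAL-H gives the allylic alcohol without touching the diene geometry.

Step 7
Reactants: 10 (2E,6R)-2,6-dimethyl-3-(prop-1-en-2-yl)-6-(triethylsilyloxy)octa-2,7-dien-1-ol
Product: 11 (2E,6R)-1-bromo-2,6-dimethyl-3-(prop-1-en-2-yl)-6-(triethylsilyloxy)octa-2,7-diene
Conditions: CBr4, PPh3, 2,6-lutidine, CH2Cl2, −20 °C; used crude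
Reagents that add atoms: carbon tetrabromide, BrC(Br)(Br)Br
Why: Appel bromination of the primary allylic alcohol under buffered conditions gives the allylic bromide by SN2 at C1 without allylic transposition.

Step 8
Reactants: 12 prenylmagnesium chloride (3-methylbut-2-en-1-ylmagnesium chloride, THF solution)
Product: 13 3,3-dimethylpent-4-en-2-one
Conditions: Ac2O (3 equiv), THF, −78 °C, inverse addition
Reagents that add atoms: acetic anhydride, CC(=O)OC(C)=O
Why: Acylation of an allylic Grignard reagent occurs with allylic transposition through a six-membered SE2′ transition state, so the prenyl reagent delivers the α,α-dimethyl β,γ-unsaturated methyl ketone that holds C2 to C6 with C18 and C19.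

Step 9
Reactants: 13 3,3-dimethylpent-4-en-2-one; 11 (2E,6R)-1-bromo-2,6-dimethyl-3-(prop-1-en-2-yl)-6-(triethylsilyloxy)octa-2,7-diene
Product: 15 (7E,11R)-3,3,7,11-tetramethyl-8-(prop-1-en-2-yl)-11-(triethylsilyloxy)trideca-1,7,12-trien-4-one, via lithium enolate 14 (not isolated)
Conditions: 13 (1.5 equiv), LDA, THF, −78 °C; then 11, −78 to 0 °C
Reagents that add atoms: none
Why: Kinetic lithium enolate alkylation: 13 can enolise only at its methyl group (C2), and this enolate displaces the primary allylic bromide at C1 by SN2 to forge the C1–C2 bond.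

Step 10
Reactants: 15 (7E,11R)-3,3,7,11-tetramethyl-8-(prop-1-en-2-yl)-11-(triethylsilyloxy)trideca-1,7,12-trien-4-one
Product: 16 (4S,7E,11R)-3,3,7,11-tetramethyl-8-(prop-1-en-2-yl)-11-(triethylsilyloxy)trideca-1,7,12-trien-4-ol
Conditions: (R)-2-methyl-CBS-oxazaborolidine (0.2 equiv), catecholborane, toluene, −78 to −20 °C
Reagents that add atoms: none
Why: CBS reduction: the oxazaborolidine differentiates the tertiary alkyl group from the primary CH2 chain, so the (R)-catalyst should deliver hydride to the face that gives the (4S)-carbinol (C3 of the target), and catecholborane at low temperature does not hydroborate the alkenes.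

Step 11
Reactants: 16 (4S,7E,11R)-3,3,7,11-tetramethyl-8-(prop-1-en-2-yl)-11-(triethylsilyloxy)trideca-1,7,12-trien-4-ol
Product: 17 (4R,7E,11R)-4-bromo-3,3,7,11-tetramethyl-8-(prop-1-en-2-yl)-11-(triethylsilyloxy)trideca-1,7,12-triene
Conditions: PPh3, CBr4, 2,6-lutidine, toluene, 0 to 40 °C
Reagents that add atoms: carbon tetrabromide, BrC(Br)(Br)Br
Why: Appel reaction: bromide displaces the alkoxyphosphonium group in an SN2 step with inversion, converting the (S)-carbinol into the (R)-bromide that is C3 of the target, and the buffered, non-ionising medium is chosen to suppress ionisation at this neopentyl-type centre.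

Step 12
Reactants: 17 (4R,7E,11R)-4-bromo-3,3,7,11-tetramethyl-8-(prop-1-en-2-yl)-11-(triethylsilyloxy)trideca-1,7,12-triene
Product: 18 (3R,5S,10R,13R)-3-bromo-13-(triethylsilyloxy)labda-8,14-diene (silyl ether of the target)
Conditions: CH2Cl2 (0.05 M), BHT, 1.5 GPa (15 kbar), 80 °C
Reagents that add atoms: none
Why: Pressure-accelerated type 1 intramolecular Diels–Alder reaction: the C7=C8–C9=C10 diene and the C5=C6 vinyl group add suprafacially in a concerted, asynchronous [4+2] process in which the bond between the two CH2 termini (C6–C7) runs ahead of the congested C5–C10 bond, and the tetrasubstituted C8=C9 alkene appears as the new π bond. The closest known reaction type is the thermal cyclisation of unactivated 1,7,9-decatrienes with a 1,1-disubstituted diene terminus to angularly methylated trans-decalins; high pressure exploits the strongly negative activation volume so that the twisted diene should react below the temperatures at which [1,5]-hydrogen shift from the inside C20 methyl or loss of HBr would compete. Ring B closes as the cyclohexene of the cycloaddition and ring A closes with it as the six-membered ring spanned by the C1–C4 tether (fused mode, tether anti in a chair-like arrangement). C5 and C10 are set relative to each other by the (E)-geometry of C9=C10 (C1 outside, C20 inside) and the anti transition state, which places H5 and C20 trans, and relative to C3 by the chair tether that keeps the C3–Br bond equatorial, which corresponds to the (3R,5S,10R) isomer. The step needs fused over bridged regiochemistry and reaction of C5=C6 in preference to the side-chain vinyl group (both secured by tether length, since C14=C15 could only close a strained bridgehead alkene through a three-atom type 2 tether), trans over cis fusion (the C4 gem-dimethyl group clashes with C9 and its substituent in the syn arrangement) and π-facial selectivity, for which the equatorial preference of bromine is the weakest control element.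

Step 13
Reactants: 18 (3R,5S,10R,13R)-3-bromo-13-(triethylsilyloxy)labda-8,14-diene
Product: 19 CNP0103973.1, (3R,5S,10R,13R)-3-bromolabda-8,14-dien-13-ol
Conditions: TBAF, THF, 0 °C to rt
Reagents that add atoms: none
Why: Fluoride-mediated cleavage of the tertiary triethylsilyl ether releases the C13 alcohol without affecting the secondary bromide or the alkenes.

Compound list
1 | (R)-(−)-linalool, (3R)-3,7-dimethylocta-1,6-dien-3-ol | C=C[C@](C)(O)CCC=C(C)C | starting material
2 | triethyl(((3R)-3,7-dimethylocta-1,6-dien-3-yl)oxy)silane | C=C[C@](C)(O[Si](CC)(CC)CC)CCC=C(C)C | intermediate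
3 | secondary ozonide of 2 (1,2,4-trioxolane across the former isopropylidene alkene) | C=C[C@](C)(O[Si](CC)(CC)CC)CCC1OOC(C)(C)O1 | intermediate (not isolated)
4 | (R)-4-methyl-4-(triethylsilyloxy)hex-5-enal | C=C[C@](C)(O[Si](CC)(CC)CC)CCC=O | intermediate
5 | (R)-3-methyl-3-(triethylsilyloxy)hept-1-en-6-yne | C=C[C@](C)(O[Si](CC)(CC)CC)CCC#C | intermediate
6 | lithium acetylide of 5 | C=C[C@](C)(O[Si](CC)(CC)CC)CCC#C[Li] | intermediate (not isolated)
7 | methyl (R)-6-methyl-6-(triethylsilyloxy)oct-7-en-2-ynoate | C=C[C@](C)(O[Si](CC)(CC)CC)CCC#CC(=O)OC | intermediate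
8 | alkenylcopper adduct: methyl 2-cuprio-3-isopropenyl-2-enoate, copper cis to isopropenyl | C=C[C@](C)(O[Si](CC)(CC)CC)CC/C(C(C)=C)=C(/[Cu])C(=O)OC | intermediate (not isolated)
9 | methyl (2E,6R)-2,6-dimethyl-3-(prop-1-en-2-yl)-6-(triethylsilyloxy)octa-2,7-dienoate | C=C[C@](C)(O[Si](CC)(CC)CC)CC/C(C(C)=C)=C(/C)C(=O)OC | intermediate
10 | (2E,6R)-2,6-dimethyl-3-(prop-1-en-2-yl)-6-(triethylsilyloxy)octa-2,7-dien-1-ol | C=C[C@](C)(O[Si](CC)(CC)CC)CC/C(C(C)=C)=C(/C)CO | intermediate
11 | (2E,6R)-1-bromo-2,6-dimethyl-3-(prop-1-en-2-yl)-6-(triethylsilyloxy)octa-2,7-diene | C=C[C@](C)(O[Si](CC)(CC)CC)CC/C(C(C)=C)=C(/C)CBr | intermediate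
12 | prenylmagnesium chloride | CC(C)=CC[Mg]Cl | starting material
13 | 3,3-dimethylpent-4-en-2-one | CC(=O)C(C)(C)C=C | intermediate
14 | lithium enolate of 13 (enolised at the methyl group) | [Li]OC(=C)C(C)(C)C=C | intermediate (not isolated)
15 | (7E,11R)-3,3,7,11-tetramethyl-8-(prop-1-en-2-yl)-11-(triethylsilyloxy)trideca-1,7,12-trien-4-one | C=C[C@](C)(O[Si](CC)(CC)CC)CC/C(C(C)=C)=C(/C)CCC(=O)C(C)(C)C=C | intermediate
16 | (4S,7E,11R)-3,3,7,11-tetramethyl-8-(prop-1-en-2-yl)-11-(triethylsilyloxy)trideca-1,7,12-trien-4-ol | C=C[C@](C)(O[Si](CC)(CC)CC)CC/C(C(C)=C)=C(/C)CC[C@H](O)C(C)(C)C=C | intermediate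
17 | (4R,7E,11R)-4-bromo-3,3,7,11-tetramethyl-8-(prop-1-en-2-yl)-11-(triethylsilyloxy)trideca-1,7,12-triene | C=C[C@](C)(O[Si](CC)(CC)CC)CC/C(C(C)=C)=C(/C)CC[C@@H](Br)C(C)(C)C=C | intermediate
18 | (3R,5S,10R,13R)-3-bromo-13-(triethylsilyloxy)labda-8,14-diene; trans-decalin, bromine equatorial and cis to the C10 methyl | C=C[C@](C)(O[Si](CC)(CC)CC)CCC1=C(C)CC[C@@H]2C(C)(C)[C@H](Br)CC[C@@]12C | intermediate
19 | CNP0103973.1, (3R,5S,10R,13R)-3-bromolabda-8,14-dien-13-ol | C=C[C@](C)(O)CCC1=C(C)CC[C@@H]2C(C)(C)[C@H](Br)CC[C@@]12C | target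

Total step count: 13. Longest linear sequence: 12 steps (steps 1–7 and 9–13, from (R)-linalool); step 8 prepares the ketone partner.

Steps most likely to fail

Step 5. The alkenylcopper species may isomerise through the allenoate before the slow C-methylation, or methylation may stay incomplete, which would erode the geometry of C9=C10. The fallback sets out from aldehyde 4 and comes back at alcohol 10. Roskamp homologation of 4 with ethyl diazoacetate and SnCl2 should give the ethyl β-keto ester F1. C-Methylation (K2CO3, MeI, acetone) gives the α-methyl β-keto ester F2. Enol tosylation under non-chelating conditions (TsCl, N-methylimidazole, Et3N) gives the (E)-enol tosylate F3. Suzuki–Miyaura coupling with isopropenylboronic acid pinacol ester (Pd(OAc)2, SPhos, K3PO4) replaces the tosylate with retention and gives the ethyl dienoate F4. DIBAL-H reduction of F4 gives 10.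

Step 11. The activated neopentyl-type carbinol may ionise with participation of the neighbouring vinyl group (cyclopropylcarbinyl or 1,2-shift pathways) or eliminate instead of undergoing SN2, with loss of configuration. The fallback sets out from allylic bromide 11 and comes back at bromide 17; it installs bromine while C5 is still an ester carbon, which removes the π-participation and disfavours ionisation. Bromide 11 alkylates the kinetic lithium enolate of ethyl 2,2-dimethylacetoacetate to give the β-keto ester F5. (R)-CBS reduction with catecholborane gives the (S)-hydroxy ester F6. Appel bromination (PPh3, CBr4, warmed if needed) gives the (R)-bromo ester F7 with inversion. DIBAL-H at −78 °C gives the bromo aldehyde F8. Wittig methylenation (Ph3P=CH2) installs C6 and gives 17.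

Step 12. The twisted, fully substituted diene may add too slowly to the unactivated alkene, [1,5]-hydrogen shift may intervene, and the π-facial control by the C3 bromide or the trans over cis preference may be insufficient. The fallback sets out from allylic bromide 11, reaches the bromo aldehyde F8 exactly as in the fallback to step 11, and comes back at silyl ether 18. Wittig reaction of F8 with (triphenylphosphoranylidene)acetaldehyde gives the (E)-enal F9, in which C6 carries a removable formyl activating group. An endo-selective intramolecular Diels–Alder reaction under Me2AlCl promotion, or under chiral imidazolidinone iminium catalysis for reagent control of the π-face, forms the same two ring bonds at low temperature and gives the 6-formyl decalin F10. Tsuji–Wilkinson decarbonylation with stoichiometric RhCl(PPh3)3 in hot toluene removes the formyl group and gives 18.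

Further compounds
F1 | step 5 | ethyl (R)-6-methyl-3-oxo-6-(triethylsilyloxy)oct-7-enoate | C=C[C@](C)(O[Si](CC)(CC)CC)CCC(=O)CC(=O)OCC
F2 | step 5 | ethyl (6R)-2,6-dimethyl-3-oxo-6-(triethylsilyloxy)oct-7-enoate (both C2 epimers) | C=C[C@](C)(O[Si](CC)(CC)CC)CCC(=O)C(C)C(=O)OCC
F3 | step 5 | ethyl (2E,6R)-2,6-dimethyl-3-(tosyloxy)-6-(triethylsilyloxy)octa-2,7-dienoate | C=C[C@](C)(O[Si](CC)(CC)CC)CC/C(OS(=O)(=O)c1ccc(C)cc1)=C(/C)C(=O)OCC
F4 | step 5 | ethyl (2E,6R)-2,6-dimethyl-3-(prop-1-en-2-yl)-6-(triethylsilyloxy)octa-2,7-dienoate | C=C[C@](C)(O[Si](CC)(CC)CC)CC/C(C(C)=C)=C(/C)C(=O)OCC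
F5 | step 11 | ethyl (6E,10R)-2,2,6,10-tetramethyl-3-oxo-7-(prop-1-en-2-yl)-10-(triethylsilyloxy)dodeca-6,11-dienoate | C=C[C@](C)(O[Si](CC)(CC)CC)CC/C(C(C)=C)=C(/C)CCC(=O)C(C)(C)C(=O)OCC
F6 | step 11 | ethyl (3S,6E,10R)-3-hydroxy-2,2,6,10-tetramethyl-7-(prop-1-en-2-yl)-10-(triethylsilyloxy)dodeca-6,11-dienoate | C=C[C@](C)(O[Si](CC)(CC)CC)CC/C(C(C)=C)=C(/C)CC[C@H](O)C(C)(C)C(=O)OCC
F7 | step 11 | ethyl (3R,6E,10R)-3-bromo-2,2,6,10-tetramethyl-7-(prop-1-en-2-yl)-10-(triethylsilyloxy)dodeca-6,11-dienoate | C=C[C@](C)(O[Si](CC)(CC)CC)CC/C(C(C)=C)=C(/C)CC[C@@H](Br)C(C)(C)C(=O)OCC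
F8 | step 11 | (3R,6E,10R)-3-bromo-2,2,6,10-tetramethyl-7-(prop-1-en-2-yl)-10-(triethylsilyloxy)dodeca-6,11-dienal | C=C[C@](C)(O[Si](CC)(CC)CC)CC/C(C(C)=C)=C(/C)CC[C@@H](Br)C(C)(C)C=O
F9 | step 12 | (2E,5R,8E,12R)-5-bromo-4,4,8,12-tetramethyl-9-(prop-1-en-2-yl)-12-(triethylsilyloxy)tetradeca-2,8,13-trienal | C=C[C@](C)(O[Si](CC)(CC)CC)CC/C(C(C)=C)=C(/C)CC[C@@H](Br)C(C)(C)/C=C/C=O
F10 | step 12 | 6-formyl derivative of 18, formyl group on C6 cis to H5 | C=C[C@](C)(O[Si](CC)(CC)CC)CCC1=C(C)C[C@@H](C=O)[C@@H]2C(C)(C)[C@H](Br)CC[C@@]12C
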